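**Assumptions:** (i) Carbonate 6 is prepared, not bought, and is counted as a step. (ii) The sense of induction of the new step 8 cannot be predicted in advance; (S)-TRIP is written, and the antipode that gives (2S) is fixed in the first screen.

## Retrosynthetic overview
1. Kazinol B (16) ⇐ its 7-O-TIPS ether 15 by desilylation.
2. The flavan dihydropyran ring (O1–C2 and C3–C4 bonds, C2 stereocentre) is formed last, by a chiral-Brønsted-acid-catalysed oxa-[4+2] of an o-quinone methide (from salicyl alcohol 14) with B-ring styrene 10.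
3. Styrene 10 ⇐ aldehyde 8 (Wittig). The 2,2-dimethylpyran ring and the C-prenyl group of 8 come from one thermal double Claisen of mixed bis-ether 7.
4. 7 ⇐ 3,4-dihydroxybenzaldehyde (4-O-propargylation, then Pd reverse prenylation); 14 ⇐ 2,4-dihydroxybenzaldehyde (TIPS, NaBH4).
5. Ring order: chromene pyran ring first, flavan pyran ring second.

## Route

**Step 1**
Reactants: 1 (3,4-dihydroxybenzaldehyde); 2 (3-chloro-3-methylbut-1-yne)
Product: 3, 3-hydroxy-4-[(2-methylbut-3-yn-2-yl)oxy]benzaldehyde
Conditions: 2 (1.3 equiv), K2CO3 (1.1 equiv), KI, CuI (2 mol%), DMF, rt → 40 °C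
Reagents that add atoms: 3-chloro-3-methylbut-1-yne, CC(C)(Cl)C#C
Why: The 4-OH (para to CHO) is far more acidic than the 3-OH, so with one equivalent of base only the 4-phenoxide is alkylated (Cu-assisted propargylic etherification with a tertiary propargyl chloride).

**Step 2**
Reactants: 4 (2-methylbut-3-en-2-ol); 5 (di-tert-butyl dicarbonate)
Product: 6, tert-butyl (2-methylbut-3-en-2-yl) carbonate
Conditions: n-BuLi, THF, −78 → 0 °C; then Boc2O, 0 °C → rt
Reagents that add atoms: Boc2O, CC(C)(C)OC(=O)OC(=O)OC(C)(C)C
Why: Standard O-acylation of a tertiary lithium alkoxide.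

**Step 3**
Reactants: 3; 6
Product: 7, 3-[(2-methylbut-3-en-2-yl)oxy]-4-[(2-methylbut-3-yn-2-yl)oxy]benzaldehyde
Conditions: 6 (1.5 equiv), Pd(PPh3)4 (3 mol%), 4 Å MS, THF, 0 °C
Reagents that add atoms: carbonate 6, CC(C)(C)OC(=O)OC(C)(C)C=C
Why: Tsuji–Trost O-allylation; at low temperature the phenoxide attacks the more substituted terminus of the 1,1-dimethylallyl-Pd cation, giving the tertiary ("reverse-prenyl") aryl ether.

**Step 4**
Reactants: 7
Product: 8, 8-hydroxy-2,2-dimethyl-7-(3-methylbut-2-en-1-yl)-2H-chromene-6-carbaldehyde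
Conditions: PhNEt2 (0.1 M), Ar, 120 °C (1 h) then 185 °C (2–3 h)
Reagents that add atoms: none
Why: Two independent aromatic Claisen rearrangements, each with only one free ortho carbon: the 1,1-dimethylallyl ether shifts to C2 to give the linear prenyl group and free 3-OH, and the propargyl ether shifts to C5 (allenyl phenol → 1,5-H shift → oxa-6π closure) to give the 2,2-dimethyl-2H-chromene.

**Step 5**
Reactants: 8; 9 (methyltriphenylphosphonium bromide)
Product: 10, 6-ethenyl-2,2-dimethyl-7-(3-methylbut-2-en-1-yl)-2H-chromen-8-ol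
Conditions: Ph3PCH3Br (3 equiv), KOtBu (3 equiv), THF, 0 °C → rt; store cold with BHT
Reagents that add atoms: methyltriphenylphosphonium bromide, C[P+](c1ccccc1)(c1ccccc1)c1ccccc1.[Br-]
Why: Wittig methylenation of a non-enolisable aldehyde; excess ylide absorbs the phenol proton, and the phenoxide is meta to CHO so it does not deactivate it.

**Step 6**
Reactants: 11 (2,4-dihydroxybenzaldehyde); 12 (triisopropylsilyl chloride)
Product: 13, 2-hydroxy-4-[(triisopropylsilyl)oxy]benzaldehyde
Conditions: TIPSCl (1.05 equiv), imidazole, CH2Cl2, 0 °C → rt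
Reagents that add atoms: TIPSCl, CC(C)[Si](Cl)(C(C)C)C(C)C
Why: The 2-OH is hydrogen-bonded to the aldehyde and unreactive, so silylation occurs only at the 4-OH.

**Step 7**
Reactants: 13
Product: 14, 2-(hydroxymethyl)-5-[(triisopropylsilyl)oxy]phenol
Conditions: NaBH4, THF/EtOH, 0 °C; pH 7 work-up, use without acidic chromatography
Reagents that add atoms: none
Why: Borohydride reduction of the aldehyde; the aryl TIPS ether survives, and the acid-sensitive salicyl alcohol is handled under neutral conditions.

**Step 8 (key step)**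
Reactants: 10; 14
Product: 15, 6-[(2S)-7-[(triisopropylsilyl)oxy]-3,4-dihydro-2H-chromen-2-yl]-2,2-dimethyl-7-(3-methylbut-2-en-1-yl)-2H-chromen-8-ol
Conditions: (S)-TRIP (10 mol%), 5 Å MS, PhCF3, −20 → 0 °C; 14 (1.5 equiv) added over 6 h
Reagents that add atoms: salicyl alcohol 14 (loses H2O), OCc1ccc(O[Si](C(C)C)(C(C)C)C(C)C)cc1O
Why: Proposed new method: a catalytic enantioselective inverse-electron-demand oxa-[4+2] between a CH2-terminated (4-unsubstituted) o-quinone methide and a p-alkoxystyrene lacking an ortho-OH directing group, giving a flavan directly. The chiral phosphoric acid dehydrates 14 (easy, because the benzylic cation is stabilised by the ortho-OH and para-OSi donors) to an o-QM that stays hydrogen-bonded to the phosphate; the terminal vinyl CH2 of 10 attacks the exocyclic CH2 (C3–C4 bond), and the developing p-alkoxybenzylic cation is closed by the phenolic oxygen inside the chiral ion pair (O1–C2 bond), with the 3,3'-aryl walls selecting the styrene face and so setting C2. The free 8-OH of 10 can give a second hydrogen bond to P=O for a two-point organised transition state. The acid is too weak to protonate the prenyl or chromene alkenes, both of which are also poorer nucleophiles than the styrene, and the bulky OTIPS shields both activated positions of 14 against self-condensation. Closest known reaction type: chiral phosphoric acid-catalysed hetero-Diels–Alder reactions of o-QMs from o-hydroxybenzhydryl alcohols with o-hydroxystyrenes, vinylindoles or enamides, and the racemic thermal o-QM/styrene flavan synthesis.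

**Step 9**
Reactants: 15
Product: 16, kazinol B, 6-[(2S)-7-hydroxy-3,4-dihydro-2H-chromen-2-yl]-2,2-dimethyl-7-(3-methylbut-2-en-1-yl)-2H-chromen-8-ol
Conditions: TBAF (1.1 equiv), AcOH (1.1 equiv), THF, 0 °C
Reagents that add atoms: none
Why: Fluoride cleavage of the aryl silyl ether under buffered conditions that leave the alkenes, phenols and the C2 benzylic ether stereocentre untouched.

## Compound list
1 | 3,4-dihydroxybenzaldehyde | O=Cc1ccc(O)c(O)c1 | starting material
2 | 3-chloro-3-methylbut-1-yne | CC(C)(Cl)C#C | starting material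
3 | 3-hydroxy-4-[(2-methylbut-3-yn-2-yl)oxy]benzaldehyde | O=Cc1ccc(OC(C)(C)C#C)c(O)c1 | intermediate
4 | 2-methylbut-3-en-2-ol | CC(C)(O)C=C | starting material
5 | di-tert-butyl dicarbonate | CC(C)(C)OC(=O)OC(=O)OC(C)(C)C | starting material
6 | tert-butyl (2-methylbut-3-en-2-yl) carbonate | CC(C)(C)OC(=O)OC(C)(C)C=C | intermediate
7 | 3-[(2-methylbut-3-en-2-yl)oxy]-4-[(2-methylbut-3-yn-2-yl)oxy]benzaldehyde | O=Cc1ccc(OC(C)(C)C#C)c(OC(C)(C)C=C)c1 | intermediate
8 | 8-hydroxy-2,2-dimethyl-7-(3-methylbut-2-en-1-yl)-2H-chromene-6-carbaldehyde | CC(C)=CCc1c(C=O)cc2c(c1O)OC(C)(C)C=C2 | intermediate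
9 | methyltriphenylphosphonium bromide | C[P+](c1ccccc1)(c1ccccc1)c1ccccc1.[Br-] | starting material
10 | 6-ethenyl-2,2-dimethyl-7-(3-methylbut-2-en-1-yl)-2H-chromen-8-ol | CC(C)=CCc1c(C=C)cc2c(c1O)OC(C)(C)C=C2 | intermediate
11 | 2,4-dihydroxybenzaldehyde | O=Cc1ccc(O)cc1O | starting material
12 | triisopropylsilyl chloride | CC(C)[Si](Cl)(C(C)C)C(C)C | starting material
13 | 2-hydroxy-4-[(triisopropylsilyl)oxy]benzaldehyde | O=Cc1ccc(O[Si](C(C)C)(C(C)C)C(C)C)cc1O | intermediate
14 | 2-(hydroxymethyl)-5-[(triisopropylsilyl)oxy]phenol | OCc1ccc(O[Si](C(C)C)(C(C)C)C(C)C)cc1O | intermediate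
15 | 7-O-TIPS kazinol B, (2S) | CC(C)=CCc1c([C@@H]2CCc3ccc(O[Si](C(C)C)(C(C)C)C(C)C)cc3O2)cc2c(c1O)OC(C)(C)C=C2 | intermediate
16 | kazinol B, (2S) | CC(C)=CCc1c([C@@H]2CCc3ccc(O)cc3O2)cc2c(c1O)OC(C)(C)C=C2 | target

## Summary
Total steps: 9. Longest linear sequence: 6 (steps 1, 3, 4, 5, 8, 9).

Three steps most likely to fail:
1. **Step 8 (proposed new asymmetric o-QM/styrene oxa-[4+2]).** The risks are low ee without a directing group, o-QM oligomerisation, and competing reaction at the prenyl alkene. Fallback (known chemistry): switch to a ketone-reduction/Mitsunobu flavan synthesis.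
   - Make the 6-acetyl analogue of 8 from 3,4-dihydroxyacetophenone by steps 1, 3 and 4.
   - Claisen–Schmidt condensation with 2-O-protected 13, then selective 1,4-reduction of the enone (Stryker's reagent).
   - (S)-Me-CBS/BH3·SMe2 reduction to the (R)-benzylic alcohol.
   - Unmask the phenol and close the ring by Mitsunobu reaction (PPh3/DIAD, inversion) to the (2S)-flavan, then TBAF.
2. **Step 3 (Pd reverse prenylation next to a bulky tertiary propargyl ether, terminal alkyne present).** The risks are a slow reaction, linear O-prenyl ether, or Pd-induced loss of the propargyl ether. Fallback: O-allylate 3 with allyl bromide/K2CO3, run the same thermal cascade to the 7-allyl chromene aldehyde, then convert allyl to prenyl by cross-metathesis with 2-methyl-2-butene (Grubbs II).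
3. **Step 4 (one-pot double Claisen at up to 185 °C).** The risks are loss of isoprene from the tertiary allyl ether, and ene or cyclisation side reactions of the o-prenyl phenol/aldehyde. Fallback: decouple the two events. Cyclise 3 alone to 8-hydroxy-2,2-dimethyl-2H-chromene-6-carbaldehyde, then reverse-prenylate the now unhindered chromen-8-ol with 6/Pd(0) and run a separate allyl Claisen at ≤120 °C (one extra step).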